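**Retrosynthetic overview**

1. Numbering: ring A is C1 (gem-diprenyl), C2 (C=O), C3 (spiro), C4 (C=O), C5 (isobutyryl), C6 (enol); ring B is C3, C8, C9, C10, C11, C12; ring C is C9, C10, C13, C14, C15.
2. Feature the plan rests on: C11 of ring B is a tertiary carbinol (methyl, C12, ring-fusion C10) whose oxygen is 1,3-cis-diaxial to the C2 carbonyl on spiro carbon C3. Ring B is therefore cut at C11–C12 (C10 acetyl plus a C12 iodomethyl group on a C3 malonate, SmI2 Barbier closure), and O11 lactonises on the cis ester so that C11 and C3 are set together.
3. Ring A is cut at C1–C2 and C4–C5: the dianion of 5-methylhexane-2,4-dione opens the lactone (C2) and then closes on the C4 methyl ester; C1 diprenylation comes last.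
4. The iodo ketone comes from (S)-limonene: epoxidation and periodate cleavage, amine aldol (ring C, C9–C15), silylation, Knoevenagel condensation and borohydride reduction (C8–C3), ozonolysis (C10 acetyl), alkylation with CH2I2 (C12).
5. Order of ring formation: ring C, then ring B together with the lactone bridge, then ring A.

Key step: step 9

Remark on the chemistry: the acyl triones 16, 17 and 19 are tautomeric and are written in the C6 enol form of the target; 15 is written as the open keto form although it may rest as the C2 hemiketal with O11.

**Route**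

Step 1
Reactants: 1 (S)-limonene
Product: 2 (4S)-limonene 1,2-oxide (cis/trans mixture at the epoxide)
Conditions: mCPBA (1.05 equiv), NaHCO3, CH2Cl2, 0 °C
Reagents that add atoms: mCPBA, O=C(OO)c1cccc(Cl)c1
Why: Prilezhaev epoxidation is selective for the electron-richer trisubstituted ring alkene over the isopropenyl group, and both epoxide diastereomers converge in step 2, so only the limonene stereocentre (later C10) matters.

Step 2
Reactants: 2 (4S)-limonene 1,2-oxide
Product: 3 (3S)-6-oxo-3-(prop-1-en-2-yl)heptanal
Conditions: H5IO6 (1.2 equiv), THF/H2O, 0 °C to rt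
Reagents that add atoms: water, O
Why: Acid-promoted epoxide hydrolysis to the trans-diol and Malaprade glycol cleavage in the same pot should give the keto aldehyde without touching the isopropenyl group or the stereocentre.

Step 3
Reactants: 3 (3S)-6-oxo-3-(prop-1-en-2-yl)heptanal
Product: 4 (1R,2S,5S)-2-hydroxy-2-methyl-5-(prop-1-en-2-yl)cyclopentane-1-carbaldehyde
Conditions: piperidine (0.2 equiv), AcOH (0.2 equiv), CH2Cl2, 0 °C, quenched with pH 7 buffer at the aldol stage
Reagents that add atoms: none
Why: Enamine-mediated intramolecular aldol addition (5-enolexo-exo-trig) of the aldehyde α-carbon to the methyl ketone forms C9–C15 and ring C; because the aldol is reversible and C9 is enolisable, the material should collect in the isomer with formyl trans to the C10 isopropenyl group and the C15 hydroxyl cis to formyl (internal hydrogen bond, methyl trans to formyl).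

Step 4
Reactants: 4 hydroxy aldehyde
Product: 5 triethylsilyl ether of 4
Conditions: TESOTf (1.3 equiv), 2,6-lutidine (2.5 equiv), CH2Cl2, −78 °C
Reagents that add atoms: triethylsilyl triflate, CC[Si](CC)(CC)OS(=O)(=O)C(F)(F)F
Why: Silyl triflate/lutidine silylation of the tertiary alcohol at low temperature should outpace retro-aldol and dehydration, and the triethylsilyl ether is robust enough for the hydride, ozone, NaH and carbanion steps yet leaves with fluoride at the end.

Step 5
Reactants: 5 silyloxy aldehyde; 6 dimethyl malonate
Product: 7 alkylidene malonate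
Conditions: TiCl4 (2 equiv), pyridine (4 equiv), THF, 0 °C to rt
Reagents that add atoms: dimethyl malonate, COC(=O)CC(=O)OC
Why: Knoevenagel condensation under Lehnert conditions works on hindered α-branched aldehydes at 0 °C, which should keep the β-silyloxy group from eliminating, and C9 rests in its thermodynamic configuration (trans to isopropenyl).

Step 6
Reactants: 7 alkylidene malonate
Product: 8 alkyl malonate
Conditions: NaBH4 (1.1 equiv), MeOH/THF, 0 °C
Reagents that add atoms: none
Why: Borohydride conjugate reduction of the doubly activated alkylidene malonate is fast at 0 °C and should leave the esters, the isopropenyl group and the silyl ether alone.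

Step 7
Reactants: 8 alkyl malonate
Product: 9 acetyl malonate
Conditions: O3, CH2Cl2, −78 °C; then PPh3, −78 °C to rt
Reagents that add atoms: ozone, [O-][O+]=O
Why: Ozonolysis with reductive work-up cleaves the only alkene to the C10 acetyl group; C10 becomes α to a ketone but is trans to the C9 side chain, its stable configuration.

Step 8
Reactants: 9 acetyl malonate; 10 diiodomethane
Product: 11 iodomethyl acetyl malonate
Conditions: NaH (1.05 equiv), THF, 0 °C; then CH2I2 (8 equiv), 60 °C
Reagents that add atoms: diiodomethane, ICI
Why: C-Alkylation of the sodium malonate with excess diiodomethane installs the C12 iodomethyl group; one equivalent of base removes only the malonate proton, and aldol addition of the malonate to the acetyl group would need a trans-fused bicyclo[3.3.0]octane and so should stay unpopulated.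

Step 9
Reactants: 11 iodomethyl acetyl malonate
Product: 13 bridged C2–O11 lactone C4 methyl ester, via samarium alkoxide diester 12 (not isolated)
Conditions: SmI2 (2.5 equiv, 0.1 M in THF), Fe(dbm)3 [tris(dibenzoylmethanato)iron] (3 mol %), THF, −78 °C to rt; aq. NH4Cl
Reagents that add atoms: none
Why: Two single-electron transfers from divalent samarium turn the C12–I bond into a C12 alkylsamarium, which adds to the C10 acetyl carbonyl (C11–C12) in an intramolecular Barbier reaction; the closest known type is the SmI2 cyclization of ω-iodo ketones to cyclohexanols directed by a neighbouring ester. Ring B closes 6-exo-trig through a chair in which the trans C9 and C10 bonds of ring C are equatorial, and the lactone ring closes 5-exo-trig by acyl transfer of the samarium alkoxide 12 onto the 1,3-diaxial ester, giving a 6-oxabicyclo[3.2.1]octan-7-one. C11 is set by that chair: trivalent samarium bridges the ketone oxygen and the axial ester carbonyl, so O11 is axial (anti to H10) and the methyl equatorial, which also avoids a methyl/ester 1,3-diaxial clash. C3 is set by the lactonization, because only the ester cis to O11 can reach it; that carbonyl becomes C2 and the other stays as the C4 methyl ester. The step needs reduction of the iodide ahead of the ketone and addition to the ketone rather than to the geminal esters: the primary iodide is the most easily reduced group, HMPA is left out so that chelation is kept, and the 6-exo ketone addition should outrun three-membered attack on an ester or a 1,2-ester shift of the transient radical.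

Step 10
Reactants: 13 lactone methyl ester; 14 5-methylhexane-2,4-dione
Product: 16 silylated spiro acyl trione, via hydroxy triketone ester 15 (not isolated)
Conditions: 14 (3 equiv), LDA (6.2 equiv, commercial solution), THF, −78 to 0 °C; add 13, −78 °C to rt, then 50 °C; 1 M HCl
Reagents that add atoms: 5-methylhexane-2,4-dione, CC(=O)CC(=O)C(C)C
Why: Claisen acylation of the β-diketone dianion at its terminal carbon (C1) should open the strained bridged lactone at C2 in preference to the neopentyl C4 methyl ester, and the resulting 1,3,5-triketone enolate then closes ring A by Dieckmann-type C-acylation of C5 on the C4 ester, so the order of the two acylations places C1 next to C2 and keeps the C3 configuration.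

Step 11
Reactants: 16 silylated spiro acyl trione
Product: 17 spiro acyl trione diol
Conditions: HF·pyridine, THF, 0 °C to rt
Reagents that add atoms: none
Why: Fluoride-driven cleavage of the tertiary triethylsilyl ether under buffered conditions that the enolised acyl trione and both tertiary alcohols should tolerate; no stereocentre is touched.

Step 12
Reactants: 17 spiro acyl trione diol; 18 prenyl bromide
Product: 19 target CNP0273836.6
Conditions: NaOMe (3.5 equiv), MeOH, 0 °C; prenyl bromide (2.5 equiv), 0 °C to rt; dilute HCl
Reagents that add atoms: prenyl bromide, CC(C)=CCBr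
Why: Double C-alkylation of the C1 methylene flanked by the C2 and C6 carbonyls (the classical gem-dialkylation of acylphloroglucinol-type triones) should occur at C1 because it is the only free ring methylene, C5 being a fully substituted triacyl carbon, and the protic medium favours C- over O-alkylation; no stereocentre is formed.

**Compound list**

1 | (S)-(−)-limonene, (4S)-1-methyl-4-(prop-1-en-2-yl)cyclohexene | CC1=CC[C@H](CC1)C(C)=C | starting material
2 | (4S)-limonene 1,2-oxide, cis/trans mixture at the epoxide | CC12OC1C[C@H](CC2)C(C)=C | intermediate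
3 | (3S)-6-oxo-3-(prop-1-en-2-yl)heptanal | O=CC[C@H](CCC(C)=O)C(C)=C | intermediate
4 | (1R,2S,5S)-2-hydroxy-2-methyl-5-(prop-1-en-2-yl)cyclopentane-1-carbaldehyde (OH cis to CHO, CHO trans to isopropenyl) | O=C[C@@H]1[C@H](CC[C@]1(C)O)C(C)=C | intermediate
5 | 2-methyl-5-(prop-1-en-2-yl)-2-(triethylsilyloxy)cyclopentane-1-carbaldehyde, ring configuration as in 4 | O=C[C@@H]1[C@H](CC[C@]1(C)O[Si](CC)(CC)CC)C(C)=C | intermediate
6 | dimethyl malonate | COC(=O)CC(=O)OC | starting material
7 | dimethyl 2-{[2-methyl-5-(prop-1-en-2-yl)-2-(triethylsilyloxy)cyclopentyl]methylidene}malonate, ring configuration as in 4 | COC(=O)C(C(=O)OC)=C[C@@H]1[C@H](CC[C@]1(C)O[Si](CC)(CC)CC)C(C)=C | intermediate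
8 | dimethyl 2-{[2-methyl-5-(prop-1-en-2-yl)-2-(triethylsilyloxy)cyclopentyl]methyl}malonate, ring configuration as in 4 | COC(=O)C(C(=O)OC)C[C@@H]1[C@H](CC[C@]1(C)O[Si](CC)(CC)CC)C(C)=C | intermediate
9 | dimethyl 2-{[5-acetyl-2-methyl-2-(triethylsilyloxy)cyclopentyl]methyl}malonate (acetyl trans to the C8 chain, silyloxy cis to it) | COC(=O)C(C(=O)OC)C[C@@H]1[C@H](CC[C@]1(C)O[Si](CC)(CC)CC)C(C)=O | intermediate
10 | diiodomethane | ICI | starting material
11 | dimethyl 2-(iodomethyl)-2-{[5-acetyl-2-methyl-2-(triethylsilyloxy)cyclopentyl]methyl}malonate, ring configuration as in 9 | COC(=O)C(CI)(C(=O)OC)C[C@@H]1[C@H](CC[C@]1(C)O[Si](CC)(CC)CC)C(C)=O | intermediate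
12 | diiodosamarium C11 alkoxide of the ring B hydroxy diester (O11 axial, trans-fused rings B and C) | COC(=O)C1(C(=O)OC)C[C@@H]2[C@H](CC[C@]2(C)O[Si](CC)(CC)CC)[C@](C)(O[Sm](I)I)C1 | intermediate
13 | bridged C2–O11 γ-lactone C4 methyl ester with C15 triethylsilyl ether (O11 and C2 1,3-diaxial on ring B, ring C trans-fused) | O=C1[C@@]2(C[C@@H]3[C@H](CC[C@]3(C)O[Si](CC)(CC)CC)[C@](C)(O1)C2)C(=O)OC | intermediate
14 | 5-methylhexane-2,4-dione | CC(=O)CC(=O)C(C)C | starting material
15 | hydroxy triketone ester: C3 bears the C4 methyl ester and the 6-methyl-3,5-dioxoheptanoyl chain at C2, C11 hydroxyl free (open keto form) | COC(=O)[C@@]1(C(=O)CC(=O)CC(=O)C(C)C)C[C@@H]2[C@H](CC[C@]2(C)O[Si](CC)(CC)CC)[C@](C)(O)C1 | intermediate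
16 | spiro acyl trione with C15 triethylsilyl ether, C1 unsubstituted | C1C(=O)[C@@]2(C[C@@H]3[C@H](CC[C@]3(C)O[Si](CC)(CC)CC)[C@](C)(O)C2)C(=O)C(C(=O)C(C)C)=C1O | intermediate
17 | spiro acyl trione diol (C11 and C15 hydroxyls free), C1 unsubstituted | C1C(=O)[C@@]2(C[C@@H]3[C@H](CC[C@]3(C)O)[C@](C)(O)C2)C(=O)C(C(=O)C(C)C)=C1O | intermediate
18 | prenyl bromide, 1-bromo-3-methylbut-2-ene | CC(C)=CCBr | starting material
19 | CNP0273836.6 | CC(C)=CCC1(CC=C(C)C)C(=O)[C@@]2(C[C@@H]3[C@H](CC[C@]3(C)O)[C@](C)(O)C2)C(=O)C(C(=O)C(C)C)=C1O | target

**Step count and risks**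

Total step count: 12. Longest linear sequence: 12 steps, from (S)-limonene 1 to 19.

Steps most likely to fail:

Step 9. The alkylsamarium may be protonated before it cyclises (simple deiodination), electron transfer may go to the ketone (ketyl or pinacol chemistry), or chair and chelate control may be lost so that the C11 epimer forms, which cannot lactonise. The fallback closes ring B at C3–C12 instead and sets out from 8. Epoxidation of the isopropenyl group (mCPBA, NaHCO3, CH2Cl2, 0 °C) would give the 11,12-epoxide F1 as both C11 epimers. NaH in THF at 60 °C would then make the malonate carbanion open the epoxide at its primary carbon C12, attack at the tertiary C11 being blocked. The C11 alkoxide of the epimer with axial oxygen lactonises onto the cis ester and the route is rejoined at 13. Only that epimer can lactonise, so 13 is separated from non-lactonised material, at the cost of the material of the other epimer.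

Step 10. The dianion may acylate first at the C4 methyl ester instead of the lactone, which would invert the sense of ring A at C3; the lactone opening may also reverse, or O-acylation may intervene in the closure. The fallback tells the two carbonyls apart by oxidation state and sets out from 13. Saponification (LiOH, THF/H2O, 40 °C) and cold acidification would give lactone acid F2, since the γ-lactone can re-form only at the carboxyl cis to O11. (COCl)2 with catalytic DMF in CH2Cl2 would convert it into acid chloride F3. This C-acylates the magnesium enolate of 14 (MgCl2, pyridine, CH2Cl2) at its central carbon, forming C4–C5 and giving triacylmethane lactone F4. LDA (3 equiv, THF, −78 to 0 °C) then forms the dianion at the acetyl methyl (C1), which opens the lactone at C2 in an intramolecular 6-exo-trig Claisen closure, and the route is rejoined at 16.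

Step 3. The aldol may dehydrate to the conjugated enal, or equilibration at C15 and C9 may be incomplete. The fallback accepts the dehydration and sets out from 3.
- Piperidine/AcOH in refluxing benzene would give the (5R)-enal F5.
- Weitz–Scheffer epoxidation (H2O2, NaOH, MeOH, 0 °C) on the face away from the isopropenyl group would give epoxy aldehyde F6.
- Pinnick oxidation (NaClO2, NaH2PO4, 2-methyl-2-butene, t-BuOH/H2O) would give epoxy acid F7, and MeI/K2CO3 in DMF the epoxy ester F8.
- SmI2 (2.2 equiv) with HMPA and Me2NCH2CH2OH in THF would cleave the Cα–O bond; after equilibration of C9 with NaOMe in MeOH this gives hydroxy ester F9, with the C15 oxygen retained and the ester trans to isopropenyl.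
- TESOTf/2,6-lutidine would give the silyl ether ester F10, and DIBAL-H in toluene at −78 °C reduces it to the aldehyde, rejoining the route at 5.

**Further compounds**

F1 | step 9 | dimethyl 2-{[2-methyl-5-(2-methyloxiran-2-yl)-2-(triethylsilyloxy)cyclopentyl]methyl}malonate, both C11 epimers | COC(=O)C(C(=O)OC)C[C@@H]1[C@H](CC[C@]1(C)O[Si](CC)(CC)CC)C1(C)CO1
F2 | step 10 | C2–O11 lactone C4 carboxylic acid with C15 triethylsilyl ether | O=C1[C@@]2(C[C@@H]3[C@H](CC[C@]3(C)O[Si](CC)(CC)CC)[C@](C)(O1)C2)C(=O)O
F3 | step 10 | C2–O11 lactone C4 acid chloride with C15 triethylsilyl ether | O=C1[C@@]2(C[C@@H]3[C@H](CC[C@]3(C)O[Si](CC)(CC)CC)[C@](C)(O1)C2)C(=O)Cl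
F4 | step 10 | C2–O11 lactone bearing the 2-acetyl-4-methyl-3-oxopentanoyl group at C3 (C4–C5 formed) | O=C1[C@@]2(C[C@@H]3[C@H](CC[C@]3(C)O[Si](CC)(CC)CC)[C@](C)(O1)C2)C(=O)C(C(C)=O)C(=O)C(C)C
F5 | step 3 | (5R)-2-methyl-5-(prop-1-en-2-yl)cyclopent-1-ene-1-carbaldehyde | O=CC1=C(C)CC[C@@H]1C(C)=C
F6 | step 3 | 1,2-epoxy-2-methyl-5-(prop-1-en-2-yl)cyclopentane-1-carbaldehyde, epoxide trans to isopropenyl | O=C[C@]12O[C@@]1(C)CC[C@@H]2C(C)=C
F7 | step 3 | 1,2-epoxy-2-methyl-5-(prop-1-en-2-yl)cyclopentane-1-carboxylic acid, epoxide trans to isopropenyl | OC(=O)[C@]12O[C@@]1(C)CC[C@@H]2C(C)=C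
F8 | step 3 | methyl 1,2-epoxy-2-methyl-5-(prop-1-en-2-yl)cyclopentane-1-carboxylate, epoxide trans to isopropenyl | COC(=O)[C@]12O[C@@]1(C)CC[C@@H]2C(C)=C
F9 | step 3 | methyl 2-hydroxy-2-methyl-5-(prop-1-en-2-yl)cyclopentane-1-carboxylate, ring configuration as in 4 | COC(=O)[C@@H]1[C@H](CC[C@]1(C)O)C(C)=C
F10 | step 3 | methyl 2-methyl-5-(prop-1-en-2-yl)-2-(triethylsilyloxy)cyclopentane-1-carboxylate, ring configuration as in 4 | COC(=O)[C@@H]1[C@H](CC[C@]1(C)O[Si](CC)(CC)CC)C(C)=C
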